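**Retrosynthetic overview**

Prosogerin C is 6,7-dimethoxy-2-(3,4,5-trimethoxyphenyl)-4H-chromen-4-one; rings A and B are bought and ring C is the only ring made, in the last step.
Ring C is cut at O1–C8a and C4–C4a (aryne insertion into the C–O bond of a carboxylic acid) and at O1–C2 (conjugate ring closure).
This gives 4,5-dimethoxybenzyne (from silyl triflate 5) and 3-(3,4,5-trimethoxyphenyl)propiolic acid 4, which carries C2, C3, C4, O1, the carbonyl oxygen and ring B in one piece.
The feature the plan rests on: the methoxy groups of ring A sit on C6 and C7, symmetric about the line through the midpoints of the C6–C7 and C4a–C8a bonds, so C4a and C8a are the two equivalent carbons of 4,5-dimethoxybenzyne and only one regioisomer can form.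
Acid 4 comes from 5-ethynyl-1,2,3-trimethoxybenzene 1 by lithiation and carboxylation.

Key step: step 2

Assumption: compounds 1 and 5 are purchased as such; the target has no stereocentre, so no configuration has to be set.

**Route**

Step 1
Reactants: 1 5-ethynyl-1,2,3-trimethoxybenzene
Product: 4 3-(3,4,5-trimethoxyphenyl)propiolic acid, via lithium acetylide 2 (not isolated), via lithium propiolate 3 (not isolated)
Conditions: n-BuLi (1.05 equiv), THF, −78 °C; dry CO2 (g), −78 °C to rt; 1 M HCl, 0 °C
Reagents that add atoms: carbon dioxide, O=C=O
Why: The terminal alkyne C–H is removed cleanly by n-BuLi at −78 °C and the lithium acetylide adds to carbon dioxide (carboxylation of a metal acetylide), the aryl methyl ethers being inert under these conditions.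

Step 2
Reactants: 4 3-(3,4,5-trimethoxyphenyl)propiolic acid; 5 4,5-dimethoxy-2-(trimethylsilyl)phenyl trifluoromethanesulfonate (1.5 equiv)
Product: 9 prosogerin C (6,7-dimethoxy-2-(3,4,5-trimethoxyphenyl)-4H-chromen-4-one), via dimethoxybenzyne 6 (not isolated), via hydroxyaryl ynone 7 (not isolated), via amino enone 8 (not isolated)
Conditions: CsF (4 equiv), THF, 125 °C, sealed tube; then Et2NH followed by EtOH, rt to 50 °C, same flask
Reagents that add atoms: none
Why: Fluoride removes the silyl group of 5 and triflate departs to give the symmetric aryne 6; the cesium carboxylate of 4 adds through oxygen to one aryne carbon (O1–C8a), and the aryl anion at the neighbouring carbon attacks the ester carbonyl through a four-membered benzoxetene alkoxide that opens to the 2-acylphenoxide (C4–C4a), that is, to ynone 7. This is the known fluoride-triggered aryne insertion into the C–O bond of carboxylic acids, which with alkynoic acids runs on to chromones. Ring C then closes by 6-endo-dig oxa-Michael addition of the phenoxide oxygen to the alkyne carbon bearing ring B (O1–C2), the acid proton ending on C3; no stereocentre is formed. Regiochemistry of the insertion needs no control, because the methoxy groups on C6 and C7 make the two aryne carbons (future C4a and C8a) equivalent. Acyl transfer must outrun protonation of the aryl anion, which the hot aprotic medium favours, and the six-membered closure must outrun the five-membered one to the aurone, which an aprotic phenoxide favours because only attack at the ring-B-bearing carbon gives a stabilised allenolate. Diethylamine is held back until the aryne is spent, since it would otherwise be N-arylated, and then converts any unclosed 7 into enaminone 8, from which oxygen-for-nitrogen addition–elimination can give only the six-membered ring.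

**Compound list**

1 | 5-ethynyl-1,2,3-trimethoxybenzene | C#Cc1cc(OC)c(OC)c(OC)c1 | starting material
2 | lithium (3,4,5-trimethoxyphenyl)acetylide | [Li+].[C-]#Cc1cc(OC)c(OC)c(OC)c1 | intermediate
3 | lithium 3-(3,4,5-trimethoxyphenyl)propiolate | [Li+].[O-]C(=O)C#Cc1cc(OC)c(OC)c(OC)c1 | intermediate
4 | 3-(3,4,5-trimethoxyphenyl)propiolic acid | COc1cc(C#CC(=O)O)cc(OC)c1OC | intermediate
5 | 4,5-dimethoxy-2-(trimethylsilyl)phenyl trifluoromethanesulfonate | COc1cc(OS(=O)(=O)C(F)(F)F)c([Si](C)(C)C)cc1OC | starting material
6 | 4,5-dimethoxybenzyne (4,5-dimethoxy-1,2-didehydrobenzene) | COC1=CC#CC=C1OC | intermediate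
7 | 1-(2-hydroxy-4,5-dimethoxyphenyl)-3-(3,4,5-trimethoxyphenyl)prop-2-yn-1-one | COc1cc(O)c(C(=O)C#Cc2cc(OC)c(OC)c(OC)c2)cc1OC | intermediate
8 | (E)-3-(diethylamino)-1-(2-hydroxy-4,5-dimethoxyphenyl)-3-(3,4,5-trimethoxyphenyl)prop-2-en-1-one (push–pull alkene, drawn E; its geometry does not affect the closure) | CCN(CC)/C(=C/C(=O)c1cc(OC)c(OC)cc1O)c1cc(OC)c(OC)c(OC)c1 | intermediate
9 | prosogerin C, 6,7-dimethoxy-2-(3,4,5-trimethoxyphenyl)-4H-chromen-4-one | COc1cc2oc(-c3cc(OC)c(OC)c(OC)c3)cc(=O)c2cc1OC | target

**Step count and risks**

Total step count: 2. Longest linear sequence: 2 steps (1 to 4 to 9).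

The route has only two steps, so both are listed; step 2 is entered twice, once for each of its two stages, because they can fail by different processes.

1. Step 2, insertion stage. The cesium propiolate may lose carbon dioxide at 125 °C before it meets the aryne. Alternatively, the aryl anion formed after O-addition may be protonated (by bifluoride or unreacted acid) faster than it attacks the carbonyl, so that the sequence stops at the aryl ester. The fallback sets out from alkyne 1 and comes back at target 9, with ring A brought in as an iodophenol and C4 as carbon monoxide. Commercial 3,4-dimethoxyphenol is iodinated ortho to the hydroxyl and para to its 3-methoxy group with N-iodosuccinimide (MeCN, 0 °C) to give 2-iodo-4,5-dimethoxyphenol F1. F1 and alkyne 1 are then joined under carbon monoxide (about 20 atm) with catalytic PdCl2(dppf) in Et2NH at 120 °C (carbonylative Sonogashira coupling followed by amine-mediated closure). This should give 9 in one operation, passing through ynone 7 and enaminone 8 in the flask.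

2. Step 2, closure stage. The 2-acylphenoxide may close in part through the five-membered mode, or may be O-arylated by surplus aryne, before the amine stage can steer it. The fallback sets out from aryne precursor 5 and comes back at target 9; it replaces the alkyne by an alkene, for which only the six-membered closure exists. Compound 5 is treated under the same conditions (CsF, THF, 125 °C) with commercial (E)-3,4,5-trimethoxycinnamic acid. The same C–O insertion through aryne 6 should give (E)-1-(2-hydroxy-4,5-dimethoxyphenyl)-3-(3,4,5-trimethoxyphenyl)prop-2-en-1-one F2, which closes by 6-endo-trig oxa-Michael addition to racemic 6,7-dimethoxy-2-(3,4,5-trimethoxyphenyl)chroman-4-one F3. The crude mixture of F2 and F3 is then dehydrogenated with catalytic I2 in DMSO at 120 °C, the standard oxidation of 2'-hydroxychalcones and flavanones to flavones, to give 9.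

3. Step 1. Trapping of the acetylide by carbon dioxide may be incomplete (reprotonation by moisture carried in with the gas returns alkyne 1), and the free acid may lose carbon dioxide during concentration. The fallback sets out from alkyne 1 (through acetylide 2) and comes back at acid 4. Acetylide 2 is quenched at −78 °C with methyl chloroformate to give methyl 3-(3,4,5-trimethoxyphenyl)propiolate F4, which can be purified by chromatography and stored. F4 is saponified immediately before use (LiOH, THF–H2O, 0 °C) to lithium propiolate 3 and acidified cold with 1 M HCl to give 4.

**Further compounds**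

F1 | step 2 | 2-iodo-4,5-dimethoxyphenol | COc1cc(O)c(I)cc1OC
F2 | step 2 | (E)-1-(2-hydroxy-4,5-dimethoxyphenyl)-3-(3,4,5-trimethoxyphenyl)prop-2-en-1-one | COc1cc(O)c(C(=O)/C=C/c2cc(OC)c(OC)c(OC)c2)cc1OC
F3 | step 2 | racemic 6,7-dimethoxy-2-(3,4,5-trimethoxyphenyl)chroman-4-one | COc1cc2OC(CC(=O)c2cc1OC)c1cc(OC)c(OC)c(OC)c1
F4 | step 1 | methyl 3-(3,4,5-trimethoxyphenyl)propiolate | COC(=O)C#Cc1cc(OC)c(OC)c(OC)c1
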